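Ring A is the 4-hydroxybenzoyl ring. Ring B is the central benzene (1-aroyl, 2-OH, 4-OMe, 5-alkyl). Ring C is the terminal 4-hydroxyphenyl ring, joined to ring B by the chain Cα–Cβ–Cγ. No ring is formed in the route, since all three benzene rings are bought.
Key disconnection: the Cβ–Cγ bond (CH2–CH2, Cγ being the benzylic carbon of ring C). It leads back to two carboxylic acids, the ring-B 3-arylpropanoic acid and [4-(benzyloxy)phenyl]acetic acid, which are joined with loss of both CO2H groups in one Ni-electrocatalytic doubly decarboxylative cross-coupling.
Enabling feature: Cβ and Cγ are both unsubstituted CH2 carbons. Cβ is insulated from ring B by Cα and gives an unstabilised primary radical that Ni captures fast. Cγ sits directly on ring C, para to its oxygen, and gives a stabilised, long-lived benzylic radical. This contrast sorts the two radicals at nickel.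
Second disconnection: the ring B–C(=O) bond, made by Friedel–Crafts aroylation of commercial 3-(2,4-dimethoxyphenyl)propanoic acid at the carbon para to one OMe and ortho to the other.
End game: the ketone oxygen chelates BCl3 and singles out the neighbouring OMe for cleavage, in the same operation that removes both benzyl ethers.

Key step: step 2

Remark: the target has no stereocentre, no stereogenic axis and no C=C double bond. It is achiral, so the route needs no stereocontrol and the question of a single enantiomer does not arise.

Step 1
Reactants: 1 3-(2,4-dimethoxyphenyl)propanoic acid; 2 4-(benzyloxy)benzoyl chloride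
Product: 3 3-{5-[4-(benzyloxy)benzoyl]-2,4-dimethoxyphenyl}propanoic acid
Conditions: HFIP, rt
Reagents that add atoms: none
Why: Friedel–Crafts acylation promoted by the hydrogen-bond-donor solvent HFIP should go to C5, to which both OMe groups of 1 direct (para to 2-OMe, ortho to 4-OMe; C3 is flanked by two OMe groups and C6 is meta to both), and without a metal Lewis acid the free CO2H and the benzyl ether should be left alone.

Step 2
Reactants: 3 3-{5-[4-(benzyloxy)benzoyl]-2,4-dimethoxyphenyl}propanoic acid; 4 [4-(benzyloxy)phenyl]acetic acid (3 equiv); 5 N-hydroxyphthalimide (4 equiv)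
Product: 8 [4-(benzyloxy)phenyl](5-{3-[4-(benzyloxy)phenyl]propyl}-2,4-dimethoxyphenyl)methanone, via propanoate NHP ester 6 (not isolated), via arylacetate NHP ester 7 (not isolated)
Conditions: DIC (4 equiv), DMAP (cat.), DMF, rt; then NiCl2·6H2O (20 mol %), 4,4′,4″-tBu3-terpyridine (20 mol %), NaI, DMF, Zn(+)/RVC(−), undivided cell, constant current, rt; dilute HCl work-up
Reagents that add atoms: none
Why: Proposed new method: DIC first turns both acids into their N-hydroxyphthalimide esters 6 and 7, and cathodically generated low-valent (terpyridine)Ni then passes one electron to each ester, which loses phthalimide anion and CO2 to give the primary 2-arylethyl radical from 6 and the 4-(benzyloxy)benzyl radical from 7, while the zinc anode supplies the two electrons. The unstabilised primary radical should be trapped fast and practically irreversibly as alkyl–Ni, the longer-lived benzylic radical should add to this species, and reductive elimination from the dialkyl-Ni(III) should form the Cβ–Cγ CH2–CH2 bond. The closest known reaction type is the Ni-electrocatalytic doubly decarboxylative C(sp3)–C(sp3) cross-coupling of two redox-active esters made in situ, documented for unstabilised primary, secondary and some tertiary partners, and benzylic N-hydroxyphthalimide esters are known radical sources in Ni-catalysed reductive couplings, so what is new is the pairing of an arylacetic (benzylic) ester with a primary alkyl ester. No ring is closed and no stereocentre is created. The selectivity needed is cross-coupling over homo-coupling, and it should be secured by the different lifetimes and Ni affinities of the two radicals (set by para-oxygenated ring C on Cγ and by the insulating Cα next to ring B) and by the threefold excess of the cheap acid 4. Chemoselectivity rests on potentials and ligand shape: the electron-rich diaryl ketone is reduced only well beyond the potential at which Ni and the esters turn over, the tridentate ligand leaves no free cis site for β-hydride elimination, and the methyl and benzyl ethers are inert.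

Step 3
Reactants: 8 [4-(benzyloxy)phenyl](5-{3-[4-(benzyloxy)phenyl]propyl}-2,4-dimethoxyphenyl)methanone
Product: 9 (2-hydroxy-5-[3-(4-hydroxyphenyl)propyl]-4-methoxyphenyl)(4-hydroxyphenyl)methanone
Conditions: BCl3 (6 equiv), pentamethylbenzene (6 equiv), CH2Cl2, −78 °C to 0 °C; then H2O
Reagents that add atoms: none
Why: In this Lewis-acid ether cleavage BCl3 should remove both aryl benzyl ethers at low temperature with pentamethylbenzene as a non-basic cation scavenger, and through the six-membered chelate with the ketone oxygen it should cleave only the OMe ortho to the carbonyl (chelation-controlled demethylation), while the non-chelating OMe next to the chain stays.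

Compound list
1 | 3-(2,4-dimethoxyphenyl)propanoic acid | COc1ccc(CCC(=O)O)c(OC)c1 | starting material
2 | 4-(benzyloxy)benzoyl chloride | O=C(Cl)c1ccc(OCc2ccccc2)cc1 | starting material
3 | 3-{5-[4-(benzyloxy)benzoyl]-2,4-dimethoxyphenyl}propanoic acid | COc1cc(OC)c(C(=O)c2ccc(OCc3ccccc3)cc2)cc1CCC(=O)O | intermediate
4 | [4-(benzyloxy)phenyl]acetic acid | O=C(O)Cc1ccc(OCc2ccccc2)cc1 | starting material
5 | N-hydroxyphthalimide | O=C1c2ccccc2C(=O)N1O | starting material
6 | 1,3-dioxoisoindolin-2-yl 3-{5-[4-(benzyloxy)benzoyl]-2,4-dimethoxyphenyl}propanoate (propanoate NHP ester) | COc1cc(OC)c(C(=O)c2ccc(OCc3ccccc3)cc2)cc1CCC(=O)ON1C(=O)c2ccccc2C1=O | intermediate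
7 | 1,3-dioxoisoindolin-2-yl [4-(benzyloxy)phenyl]acetate (arylacetate NHP ester) | O=C(Cc1ccc(OCc2ccccc2)cc1)ON1C(=O)c2ccccc2C1=O | intermediate
8 | [4-(benzyloxy)phenyl](5-{3-[4-(benzyloxy)phenyl]propyl}-2,4-dimethoxyphenyl)methanone | COc1cc(OC)c(C(=O)c2ccc(OCc3ccccc3)cc2)cc1CCCc1ccc(OCc2ccccc2)cc1 | intermediate
9 | (2-hydroxy-5-[3-(4-hydroxyphenyl)propyl]-4-methoxyphenyl)(4-hydroxyphenyl)methanone (achiral) | COc1cc(O)c(C(=O)c2ccc(O)cc2)cc1CCCc1ccc(O)cc1 | target

Total step count: 3. Longest linear sequence: 3 steps (1 → 3 → 8 → 9).

Steps most likely to fail

Step 2 (Proposed new method). Self-coupling of the stabilised benzylic radical, or β-hydride elimination and protodemetalation at the alkyl–nickel stage, may outrun the cross-coupling. The fallback uses known chemistry and replaces the double radical generation by a polar sp3–sp3 Negishi coupling. It sets out from 3. DCC coupling with N-hydroxypyridine-2-thione would give the Barton ester 2-thioxopyridin-1(2H)-yl 3-{5-[4-(benzyloxy)benzoyl]-2,4-dimethoxyphenyl}propanoate F1. Visible-light irradiation of this ester with iodoform (Barton decarboxylative iodination) would give the primary iodide [4-(benzyloxy)phenyl][5-(2-iodoethyl)-2,4-dimethoxyphenyl]methanone F2. Commercial 4-(benzyloxy)benzyl chloride would be converted with Zn dust and LiCl in THF into 4-(benzyloxy)benzylzinc chloride F3. Ni(acac)2-catalysed coupling of the iodide with the benzylic zinc reagent in the presence of Bu4NI and 4-fluorostyrene (THF/NMP) would form the same CH2–CH2 bond, tolerates the ketone, and comes back to the route at 8.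

Step 1. Without a metal Lewis acid the acylation may be sluggish. Solvolysis of the acid chloride by HFIP, or acyl exchange with the free carboxylic acid, may consume the electrophile. The fallback replaces electrophilic acylation by a Pd-catalysed three-component ketone synthesis. It sets out from 1. NBS in MeCN would brominate the same C5 position to give 3-(5-bromo-2,4-dimethoxyphenyl)propanoic acid F4. A carbonylative Suzuki–Miyaura coupling with commercial 4-(benzyloxy)phenylboronic acid would follow (Pd(OAc)2, di(1-adamantyl)-n-butylphosphine, K2CO3, CO 1 atm, toluene/H2O, 90 °C). This comes back to the route at 3.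

Step 3. The chelation-controlled demethylation may stay incomplete at the temperature at which debenzylation is clean. On warming, benzyl cations that escape the scavenger may alkylate the electron-rich rings, or the second methyl ether may be lost. The fallback separates the two events into orthogonal operations. It sets out from 8. Hydrogenolysis (H2 1 atm, Pd/C, EtOAc, rt, stopped at uptake of two equivalents so that the electron-rich diaryl ketone is spared) would give the bisphenol (5-[3-(4-hydroxyphenyl)propyl]-2,4-dimethoxyphenyl)(4-hydroxyphenyl)methanone F5. MgI2 etherate in THF at reflux, which acts only through the magnesium chelate with the ketone, would then cleave the ortho OMe and comes back to the route at 9.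

Further compounds
F1 | step 2 | 2-thioxopyridin-1(2H)-yl 3-{5-[4-(benzyloxy)benzoyl]-2,4-dimethoxyphenyl}propanoate | COc1cc(OC)c(C(=O)c2ccc(OCc3ccccc3)cc2)cc1CCC(=O)ON1C=CC=CC1=S
F2 | step 2 | [4-(benzyloxy)phenyl][5-(2-iodoethyl)-2,4-dimethoxyphenyl]methanone | COc1cc(OC)c(C(=O)c2ccc(OCc3ccccc3)cc2)cc1CCI
F3 | step 2 | 4-(benzyloxy)benzylzinc chloride | Cl[Zn]Cc1ccc(OCc2ccccc2)cc1
F4 | step 1 | 3-(5-bromo-2,4-dimethoxyphenyl)propanoic acid | COc1cc(OC)c(Br)cc1CCC(=O)O
F5 | step 3 | (5-[3-(4-hydroxyphenyl)propyl]-2,4-dimethoxyphenyl)(4-hydroxyphenyl)methanone | COc1cc(OC)c(C(=O)c2ccc(O)cc2)cc1CCCc1ccc(O)cc1
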